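**Retrosynthetic overview**

1. Last step: peripheral epoxidation of the E-4,5-olefin of the macrocyclic dienolide 21 sets C4 and C5.
2. Key disconnection C6–C7: the β-carbon of a (Z)-β-iodo enoate is made a donor (alkenylchromium, a β-acylvinyl anion of reversed polarity) and adds intramolecularly to the C6 enal. This one step closes the ten-membered carbocycle, sets C6 and, by lactonisation of the alkoxide, forms the butenolide.
3. The seco chain 19 comes from a C9–C10 Paterson anti-aldol (sets C9 and C10) between the α'-benzoyloxy ethyl ketone 6 (C1–C6, from geraniol) and the α-acyloxy aldehyde 14 (C7–C9 and C11–C13).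
4. Aldehyde 14 comes from methyl propiolate and crotonaldehyde: asymmetric alkynylation (sets C8), then iodide conjugate addition with formaldehyde aldol to build the tetrasubstituted iodo-enoate.
5. Ring order: carbocycle and butenolide together (step 13), epoxide last (step 14).

Assumption: germacrane numbering is used for atom labels (C1 ketone, C4–C5 epoxide, C6 lactone CH–O, C7=C11, C8 O-methacrylate, C9 OH, C10 CHMe, C12 lactone C=O, C13 CH2OAc), and each chiral catalyst is named as the enantiomer taken to give the configuration drawn (the mirror-image catalyst is used if its sense is the opposite).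

**Route**

Step 1
Reactants: 1 geraniol
Product: 2 geranyl triethylsilyl ether
Conditions: TESCl, imidazole, CH2Cl2, 0 °C
Reagents that add atoms: triethylsilyl chloride, CC[Si](Cl)(CC)CC
Why: Imidazole-promoted silyl ether formation on the primary allylic alcohol; no stereocentre is formed.

Step 2
Reactants: 2 geranyl triethylsilyl ether
Product: 3 (E)-4-methyl-6-[(triethylsilyl)oxy]hex-4-enal
Conditions: O3 (1.0 equiv, Sudan red 7B endpoint), CH2Cl2, −78 °C; then Me2S
Reagents that add atoms: ozone, [O-][O+]=O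
Why: Chemoselective ozonolysis, because the remote 6,7-olefin is more electron-rich than the 2,3-olefin that is inductively deactivated by the allylic silyloxy group (as with geranyl acetate); the E-olefin is untouched.

Step 3
Reactants: 3 (E)-4-methyl-6-[(triethylsilyl)oxy]hex-4-enal
Product: 4 (2R,4E)-4-methyl-1-oxo-6-[(triethylsilyl)oxy]hex-4-en-2-yl benzoate
Conditions: (BzO)2, (R)-α,α-diphenylprolinol trimethylsilyl ether (10 mol %), THF, 0 °C
Reagents that add atoms: dibenzoyl peroxide, O=C(OOC(=O)c1ccccc1)c1ccccc1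
Why: Enamine-catalysed direct α-benzoyloxylation of an aldehyde, in which the bulky diarylmethyl group shields one face of the E-enamine so the peroxide oxygen enters from the other face and sets C2 as R.

Step 4
Reactants: 4 (2R,4E)-4-methyl-1-oxo-6-[(triethylsilyl)oxy]hex-4-en-2-yl benzoate
Product: 5 (3RS,4R,6E)-3-hydroxy-6-methyl-8-[(triethylsilyl)oxy]oct-6-en-4-yl benzoate
Conditions: EtMgBr, THF, −78 °C; pH 7 buffer quench at −78 °C
Reagents that add atoms: ethylmagnesium bromide, CC[Mg]Br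
Why: Grignard 1,2-addition to the aldehyde is much faster than attack on the benzoate at −78 °C and the cold neutral quench prevents 1,2-benzoyl migration; the new carbinol centre is removed in step 5.

Step 5
Reactants: 5 (3RS,4R,6E)-3-hydroxy-6-methyl-8-[(triethylsilyl)oxy]oct-6-en-4-yl benzoate
Product: 6 (4R,6E)-6-methyl-3-oxo-8-[(triethylsilyl)oxy]oct-6-en-4-yl benzoate
Conditions: Dess–Martin periodinane, CH2Cl2, 0 °C to rt
Reagents that add atoms: none
Why: Dess–Martin oxidation gives the α'-benzoyloxy ethyl ketone (an analogue of the lactate-derived Paterson ketone) without epimerising C2.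

Step 6
Reactants: 7 methyl propiolate; 8 (E)-crotonaldehyde
Product: 10 methyl (4S,5E)-4-hydroxyhept-5-en-2-ynoate, via zinc acetylide 9 (not isolated)
Conditions: Me2Zn (3 equiv), (R,R)-ProPhenol (10 mol %), Ph3P=O (20 mol %), toluene, 0 °C
Reagents that add atoms: none
Why: Trost ProPhenol dinuclear-zinc asymmetric alkynylation of an enal, in which the chiral zinc complex delivers the alkynyl group to one aldehyde face and sets the carbinol centre that becomes C8.

Step 7
Reactants: 10 methyl (4S,5E)-4-hydroxyhept-5-en-2-ynoate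
Product: 11 methyl (4S,5E)-4-(methacryloyloxy)hept-5-en-2-ynoate
Conditions: methacrylic anhydride, pyridine, DMAP (5 mol %), CH2Cl2, −20 to 0 °C
Reagents that add atoms: methacrylic anhydride, C=C(C)C(=O)OC(=O)C(C)=C
Why: DMAP-catalysed acylation installs the methacrylate of the target early, where it also prevents lactonisation and cyclic ether formation later; no stereochemical change.

Step 8
Reactants: 11 methyl (4S,5E)-4-(methacryloyloxy)hept-5-en-2-ynoate
Product: 13 methyl (2Z,4S,5E)-2-(acetoxymethyl)-3-iodo-4-(methacryloyloxy)hepta-2,5-dienoate, via hydroxymethyl iodoenoate 12 (not isolated)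
Conditions: MgI2 (1.3 equiv), monomeric CH2O (THF solution), CH2Cl2, −20 to 0 °C; then Ac2O, pyridine, DMAP (cat.), 0 °C
Reagents that add atoms: magnesium iodide, [Mg+2].[I-].[I-]; formaldehyde, C=O; acetic anhydride, CC(=O)OC(C)=O
Why: Proposed new method: iodide adds in conjugate fashion to the magnesium-activated ynoate to give a β-iodo allenolate that is hydroxymethylated by formaldehyde on the side away from iodine (anti addition, as in the known MgI2 β-iodo Morita–Baylis–Hillman coupling of propiolates and the anti hydroiodination of 2-alkynoates), giving the Z isomer with iodine cis to CO2Me, and the magnesium alkoxide is acetylated in the same flask; the closest known reaction is the MgI2- or Et2AlI-mediated three-component β-iodo Baylis–Hillman reaction.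

Step 9
Reactants: 13 methyl (2Z,4S,5E)-2-(acetoxymethyl)-3-iodo-4-(methacryloyloxy)hepta-2,5-dienoate
Product: 14 methyl (2Z,4S)-2-(acetoxymethyl)-3-iodo-4-(methacryloyloxy)-5-oxopent-2-enoate
Conditions: O3 (Sudan red 7B endpoint), CH2Cl2, −78 °C; then Me2S; used crude
Reagents that add atoms: ozone, [O-][O+]=O
Why: Ozonolysis cleaves the 1,2-disubstituted propenyl olefin in preference to the conjugated, electron-poor methacrylate and iodo-enoate olefins and unmasks the C9 aldehyde; C8 is untouched.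

Step 10
Reactants: 6 (4R,6E)-6-methyl-3-oxo-8-[(triethylsilyl)oxy]oct-6-en-4-yl benzoate; 14 methyl (2Z,4S)-2-(acetoxymethyl)-3-iodo-4-(methacryloyloxy)-5-oxopent-2-enoate
Product: 16 methyl (2Z,4S,5R,6S,8R,10E)-2-(acetoxymethyl)-8-(benzoyloxy)-5-hydroxy-3-iodo-4-(methacryloyloxy)-6,10-dimethyl-7-oxo-12-[(triethylsilyl)oxy]dodeca-2,10-dienoate, via boron enolate 15 (not isolated)
Conditions: 6, (c-Hex)2BCl, Me2NEt, Et2O, 0 °C, 2 h; then 14, −78 to −25 °C; MeOH/pH 7 buffer
Reagents that add atoms: none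
Why: Paterson boron-mediated anti-aldol, in which (c-Hex)2BCl/Me2NEt enolises only the ethyl side to the E-enolate and the chair transition state with the α'-benzoate turned toward the aldehyde (formyl hydrogen bond) sets C10 as S and C9 as R (anti) under ketone control, overriding the weaker Cornforth bias of the α-acyloxy aldehyde (a mismatched pair, so a lower ratio is expected).

Step 11
Reactants: 16 (aldol adduct)
Product: 18 methyl (2Z,4S,5R,6S,10E)-2-(acetoxymethyl)-5,12-dihydroxy-3-iodo-4-(methacryloyloxy)-6,10-dimethyl-7-oxododeca-2,10-dienoate, via triethylsilyl ether 17 (not isolated)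
Conditions: SmI2 (2.5 equiv), THF/MeOH, −78 °C, 10 min; then 1 M HCl, THF, 0 °C
Reagents that add atoms: none
Why: SmI2 reductive cleavage of the α-benzoyloxy ketone (fast at −78 °C through the chelated ketyl, whereas enoates and vinyl iodides need additives or higher temperature) removes the stereo-directing group through an enolate on the C2 side only, and the acidic work-up cleaves the primary silyl ether; no stereocentre changes.

Step 12
Reactants: 18 (diol)
Product: 19 methyl (2Z,4S,5R,6S,10E)-2-(acetoxymethyl)-5-hydroxy-3-iodo-4-(methacryloyloxy)-6,10-dimethyl-7,12-dioxododeca-2,10-dienoate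
Conditions: MnO2, CH2Cl2, rt
Reagents that add atoms: none
Why: MnO2 allylic oxidation converts only the primary allylic alcohol into the E-enal and leaves the non-allylic C9 carbinol.

Step 13
Reactants: 19 (iodo-enoate enal)
Product: 21 (4E,6R,8R,9R,10S)-13-acetoxy-9-hydroxy-8-(methacryloyloxy)-1-oxogermacra-4,7(11)-dien-12,6-olide, via hydroxy ester 20 (not isolated)
Conditions: CrCl2 (8 equiv), NiCl2 (2 mol %), DMSO/THF, rt, 2 mM, slow addition; sat. NH4Cl work-up
Reagents that add atoms: none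
Why: Nozaki–Hiyama–Kishi macrocyclisation, in which zerovalent nickel inserts into the activated vinyl C–I bond and transmetalation gives an alkenylchromium (trivalent chromium) that acts as a β-acylvinyl anion, a donor at the normally acceptor β-carbon of the enoate, adding only to the aldehyde (ketone, esters and free OH tolerated) before the chromium alkoxide lactonises onto the cis ester; C6 is set by the ring-forming transition state, predicted to place C5 and C9 on opposite faces of the enoate plane with C8–H eclipsing C7=C11 (the 6R configuration of 21), which is a prediction and not a precedent.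

Step 14
Reactants: 21 (macrocyclic dienolide)
Product: 22 (4R,5R,6S,8R,9R,10S)-13-acetoxy-4,5-epoxy-9-hydroxy-8-(methacryloyloxy)-1-oxogermacr-7(11)-en-12,6-olide (CNP0185951.1)
Conditions: mCPBA (1.1 equiv), CH2Cl2/pH 7 phosphate buffer, 0 °C
Reagents that add atoms: 3-chloroperbenzoic acid, O=C(OO)c1cccc(Cl)c1
Why: Peripheral peracid epoxidation of the only electron-rich olefin, in which C6–H eclipses the olefin plane (allylic strain with the C4 methyl) and the ring blocks the face carrying C7, so oxygen enters from the face of the lactone oxygen and gives the 4R,5R epoxide (the costunolide-to-parthenolide type of selectivity).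

**Compound list**

1 | geraniol | CC(C)=CCC/C(C)=C/CO | starting material
2 | geranyl triethylsilyl ether | CC(C)=CCC/C(C)=C/CO[Si](CC)(CC)CC | intermediate
3 | (E)-4-methyl-6-[(triethylsilyl)oxy]hex-4-enal | O=CCC/C(C)=C/CO[Si](CC)(CC)CC | intermediate
4 | (2R,4E)-4-methyl-1-oxo-6-[(triethylsilyl)oxy]hex-4-en-2-yl benzoate | O=C[C@H](OC(=O)c1ccccc1)C/C(C)=C/CO[Si](CC)(CC)CC | intermediate
5 | (3RS,4R,6E)-3-hydroxy-6-methyl-8-[(triethylsilyl)oxy]oct-6-en-4-yl benzoate | CCC(O)[C@H](OC(=O)c1ccccc1)C/C(C)=C/CO[Si](CC)(CC)CC | intermediate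
6 | (4R,6E)-6-methyl-3-oxo-8-[(triethylsilyl)oxy]oct-6-en-4-yl benzoate | CCC(=O)[C@H](OC(=O)c1ccccc1)C/C(C)=C/CO[Si](CC)(CC)CC | intermediate
7 | methyl propiolate | C#CC(=O)OC | starting material
8 | (E)-crotonaldehyde | C/C=C/C=O | starting material
9 | methyl 3-(methylzincio)propiolate (zinc acetylide of 7) | COC(=O)C#C[Zn]C | intermediate
10 | methyl (4S,5E)-4-hydroxyhept-5-en-2-ynoate | C/C=C/[C@H](O)C#CC(=O)OC | intermediate
11 | methyl (4S,5E)-4-(methacryloyloxy)hept-5-en-2-ynoate | C/C=C/[C@H](OC(=O)C(C)=C)C#CC(=O)OC | intermediate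
12 | methyl (2Z,4S,5E)-2-(hydroxymethyl)-3-iodo-4-(methacryloyloxy)hepta-2,5-dienoate (present as its magnesium alkoxide) | C/C=C/[C@H](OC(=O)C(C)=C)/C(I)=C(\CO)C(=O)OC | intermediate
13 | methyl (2Z,4S,5E)-2-(acetoxymethyl)-3-iodo-4-(methacryloyloxy)hepta-2,5-dienoate | C/C=C/[C@H](OC(=O)C(C)=C)/C(I)=C(\COC(C)=O)C(=O)OC | intermediate
14 | methyl (2Z,4S)-2-(acetoxymethyl)-3-iodo-4-(methacryloyloxy)-5-oxopent-2-enoate | O=C[C@H](OC(=O)C(C)=C)/C(I)=C(\COC(C)=O)C(=O)OC | intermediate
15 | (2E,4R,6E)-3-[(dicyclohexylboranyl)oxy]-6-methyl-8-[(triethylsilyl)oxy]octa-2,6-dien-4-yl benzoate (E-boron enolate of 6) | C/C=C(/OB(C1CCCCC1)C1CCCCC1)[C@H](OC(=O)c1ccccc1)C/C(C)=C/CO[Si](CC)(CC)CC | intermediate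
16 | methyl (2Z,4S,5R,6S,8R,10E)-2-(acetoxymethyl)-8-(benzoyloxy)-5-hydroxy-3-iodo-4-(methacryloyloxy)-6,10-dimethyl-7-oxo-12-[(triethylsilyl)oxy]dodeca-2,10-dienoate | C=C(C)C(=O)O[C@H](/C(I)=C(\COC(C)=O)C(=O)OC)[C@H](O)[C@H](C)C(=O)[C@H](OC(=O)c1ccccc1)C/C(C)=C/CO[Si](CC)(CC)CC | intermediate
17 | methyl (2Z,4S,5R,6S,10E)-2-(acetoxymethyl)-5-hydroxy-3-iodo-4-(methacryloyloxy)-6,10-dimethyl-7-oxo-12-[(triethylsilyl)oxy]dodeca-2,10-dienoate | C=C(C)C(=O)O[C@H](/C(I)=C(\COC(C)=O)C(=O)OC)[C@H](O)[C@H](C)C(=O)CC/C(C)=C/CO[Si](CC)(CC)CC | intermediate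
18 | methyl (2Z,4S,5R,6S,10E)-2-(acetoxymethyl)-5,12-dihydroxy-3-iodo-4-(methacryloyloxy)-6,10-dimethyl-7-oxododeca-2,10-dienoate | C=C(C)C(=O)O[C@H](/C(I)=C(\COC(C)=O)C(=O)OC)[C@H](O)[C@H](C)C(=O)CC/C(C)=C/CO | intermediate
19 | methyl (2Z,4S,5R,6S,10E)-2-(acetoxymethyl)-5-hydroxy-3-iodo-4-(methacryloyloxy)-6,10-dimethyl-7,12-dioxododeca-2,10-dienoate | C=C(C)C(=O)O[C@H](/C(I)=C(\COC(C)=O)C(=O)OC)[C@H](O)[C@H](C)C(=O)CC/C(C)=C/C=O | intermediate
20 | methyl (4E,6R,8R,9R,10S)-13-acetoxy-6,9-dihydroxy-8-(methacryloyloxy)-1-oxogermacra-4,7(11)-dien-12-oate (ten-membered ring, ester carbon cis to C6) | C=C(C)C(=O)O[C@@H]1/C(=C(\COC(C)=O)C(=O)OC)[C@H](O)/C=C(C)/CCC(=O)[C@@H](C)[C@H]1O | intermediate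
21 | (4E,6R,8R,9R,10S)-13-acetoxy-9-hydroxy-8-(methacryloyloxy)-1-oxogermacra-4,7(11)-dien-12,6-olide | C=C(C)C(=O)O[C@@H]1C2=C(COC(C)=O)C(=O)O[C@@H]2/C=C(C)/CCC(=O)[C@@H](C)[C@H]1O | intermediate
22 | (4R,5R,6S,8R,9R,10S)-13-acetoxy-4,5-epoxy-9-hydroxy-8-(methacryloyloxy)-1-oxogermacr-7(11)-en-12,6-olide (CNP0185951.1) | C=C(C)C(=O)O[C@@H]1C2=C(COC(C)=O)C(=O)O[C@@H]2[C@H]2O[C@]2(C)CCC(=O)[C@@H](C)[C@H]1O | target

**Step count and risks**

Total steps: 14. Longest linear sequence: 10 steps (steps 1–5, then 10–14); the second branch is steps 6–9.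

The three steps most likely to fail:

Step 8. The iodide addition/formaldehyde aldol on a β-substituted, γ-acyloxy ynoate is unprecedented, and the Z geometry (needed for the later lactonisation) rests on analogy. Fallback, setting out from 10 and coming back at 13: the carbon that becomes C13 is delivered from a temporary silicon tether on the C8 oxygen, so that it must end up cis to C8. Alcohol 10 is silylated with (bromomethyl)chlorodimethylsilane and Et3N to give methyl (4S,5E)-4-{[(bromomethyl)dimethylsilyl]oxy}hept-5-en-2-ynoate F1. MgI2 in MeCN at 40 °C then triggers iodide conjugate addition, and the allenolate is alkylated by the tethered CH2Br through a six-membered ring to give methyl (6S)-5-iodo-2,2-dimethyl-6-[(E)-prop-1-en-1-yl]-3,6-dihydro-2H-1,2-oxasiline-4-carboxylate F2. Tamao–Fleming oxidation (H2O2, KF, KHCO3, THF/MeOH) opens the ring to methyl (2Z,4S,5E)-4-hydroxy-2-(hydroxymethyl)-3-iodohepta-2,5-dienoate F3. Acetyl chloride with 2,4,6-collidine at −78 °C acetylates only the primary alcohol to give methyl (2Z,4S,5E)-2-(acetoxymethyl)-4-hydroxy-3-iodohepta-2,5-dienoate F4, and methacrylic anhydride with DMAP then gives 13.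

Step 11. SmI2 may also attack the β-iodo enoate or the 2-(acetoxymethyl) enoate. Fallback, setting out from 16 and coming back at 21: the benzoate is removed only after the carbon–iodine bond has been used. 16 is treated with 1 M HCl in THF to give methyl (2Z,4S,5R,6S,8R,10E)-2-(acetoxymethyl)-8-(benzoyloxy)-5,12-dihydroxy-3-iodo-4-(methacryloyloxy)-6,10-dimethyl-7-oxododeca-2,10-dienoate F5. MnO2 gives methyl (2Z,4S,5R,6S,8R,10E)-2-(acetoxymethyl)-8-(benzoyloxy)-5-hydroxy-3-iodo-4-(methacryloyloxy)-6,10-dimethyl-7,12-dioxododeca-2,10-dienoate F6. The CrCl2/NiCl2 macrocyclisation then passes through methyl (2R,4E,6R,8R,9R,10S)-13-acetoxy-2-(benzoyloxy)-6,9-dihydroxy-8-(methacryloyloxy)-1-oxogermacra-4,7(11)-dien-12-oate F7 (not isolated) to (2R,4E,6R,8R,9R,10S)-13-acetoxy-2-(benzoyloxy)-9-hydroxy-8-(methacryloyloxy)-1-oxogermacra-4,7(11)-dien-12,6-olide F8. SmI2 in THF/MeOH at −78 °C then removes the benzoate to give 21.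

Step 13. Ten-membered ring closure may give oligomers, the alkenylchromium may eliminate the allylic methacrylate to an allenoate, and the C6 configuration is only predicted. Fallback, setting out from 19 and coming back at 20 and then 21: the ring is closed as a ketone and C6 is set afterwards by a reagent-controlled reduction. Pinnick oxidation of 19 (NaClO2, NaH2PO4, 2-methylbut-2-ene) gives (2E,7S,8R,9S,10Z)-11-(acetoxymethyl)-8-hydroxy-10-iodo-12-methoxy-9-(methacryloyloxy)-3,7-dimethyl-6,12-dioxododeca-2,10-dienoic acid F9. 2,2'-Dipyridyl disulfide and PPh3 convert it into its S-(pyridin-2-yl) thioester F10. Intramolecular nickel-catalysed reductive acyl–vinyl coupling (NiCl2(dme), 4,4'-di-tert-butyl-2,2'-bipyridine, Zn, DMA, high dilution) gives methyl (4E,8R,9R,10S)-13-acetoxy-9-hydroxy-8-(methacryloyloxy)-1,6-dioxogermacra-4,7(11)-dien-12-oate F11. Reduction of the cross-conjugated C6 ketone with (S)-2-methyl-CBS-oxazaborolidine and catecholborane at −78 °C gives hydroxy ester 20, which lactonises to 21.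

**Further compounds**

F1 | step 8 | methyl (4S,5E)-4-{[(bromomethyl)dimethylsilyl]oxy}hept-5-en-2-ynoate | C/C=C/[C@H](O[Si](C)(C)CBr)C#CC(=O)OC
F2 | step 8 | methyl (6S)-5-iodo-2,2-dimethyl-6-[(E)-prop-1-en-1-yl]-3,6-dihydro-2H-1,2-oxasiline-4-carboxylate | C/C=C/[C@@H]1O[Si](C)(C)CC(C(=O)OC)=C1I
F3 | step 8 | methyl (2Z,4S,5E)-4-hydroxy-2-(hydroxymethyl)-3-iodohepta-2,5-dienoate | C/C=C/[C@H](O)/C(I)=C(\CO)C(=O)OC
F4 | step 8 | methyl (2Z,4S,5E)-2-(acetoxymethyl)-4-hydroxy-3-iodohepta-2,5-dienoate | C/C=C/[C@H](O)/C(I)=C(\COC(C)=O)C(=O)OC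
F5 | step 11 | methyl (2Z,4S,5R,6S,8R,10E)-2-(acetoxymethyl)-8-(benzoyloxy)-5,12-dihydroxy-3-iodo-4-(methacryloyloxy)-6,10-dimethyl-7-oxododeca-2,10-dienoate | C=C(C)C(=O)O[C@H](/C(I)=C(\COC(C)=O)C(=O)OC)[C@H](O)[C@H](C)C(=O)[C@H](OC(=O)c1ccccc1)C/C(C)=C/CO
F6 | step 11 | methyl (2Z,4S,5R,6S,8R,10E)-2-(acetoxymethyl)-8-(benzoyloxy)-5-hydroxy-3-iodo-4-(methacryloyloxy)-6,10-dimethyl-7,12-dioxododeca-2,10-dienoate | C=C(C)C(=O)O[C@H](/C(I)=C(\COC(C)=O)C(=O)OC)[C@H](O)[C@H](C)C(=O)[C@H](OC(=O)c1ccccc1)C/C(C)=C/C=O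
F7 | step 11 | methyl (2R,4E,6R,8R,9R,10S)-13-acetoxy-2-(benzoyloxy)-6,9-dihydroxy-8-(methacryloyloxy)-1-oxogermacra-4,7(11)-dien-12-oate | C=C(C)C(=O)O[C@@H]1/C(=C(\COC(C)=O)C(=O)OC)[C@H](O)/C=C(C)/C[C@@H](OC(=O)c2ccccc2)C(=O)[C@@H](C)[C@H]1O
F8 | step 11 | (2R,4E,6R,8R,9R,10S)-13-acetoxy-2-(benzoyloxy)-9-hydroxy-8-(methacryloyloxy)-1-oxogermacra-4,7(11)-dien-12,6-olide | C=C(C)C(=O)O[C@@H]1C2=C(COC(C)=O)C(=O)O[C@@H]2/C=C(C)/C[C@@H](OC(=O)c3ccccc3)C(=O)[C@@H](C)[C@H]1O
F9 | step 13 | (2E,7S,8R,9S,10Z)-11-(acetoxymethyl)-8-hydroxy-10-iodo-12-methoxy-9-(methacryloyloxy)-3,7-dimethyl-6,12-dioxododeca-2,10-dienoic acid | C=C(C)C(=O)O[C@H](/C(I)=C(\COC(C)=O)C(=O)OC)[C@H](O)[C@H](C)C(=O)CC/C(C)=C/C(=O)O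
F10 | step 13 | S-(pyridin-2-yl) thioester of F9 | C=C(C)C(=O)O[C@H](/C(I)=C(\COC(C)=O)C(=O)OC)[C@H](O)[C@H](C)C(=O)CC/C(C)=C/C(=O)Sc1ccccn1
F11 | step 13 | methyl (4E,8R,9R,10S)-13-acetoxy-9-hydroxy-8-(methacryloyloxy)-1,6-dioxogermacra-4,7(11)-dien-12-oate | C=C(C)C(=O)O[C@@H]1/C(=C(\COC(C)=O)C(=O)OC)C(=O)/C=C(C)/CCC(=O)[C@@H](C)[C@H]1O
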